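**Retrosynthetic overview**

1. The target is read as EGCG-(4β→6)-gallocatechin. The route rests on ring D, the phloroglucinol ring of the lower unit (C4a, C5, C6, C7, C8, C8a): its three oxygens (O5, O7, and O1 on C8a) and two carbon substituents (upper C4 on C6, lower C4 on C4a) must each be placed and told apart.
2. Ring D is cut at C5–C4a and C8–C8a (benzannulation). C5, C6, C7 and C8 come from a 3-benzyloxycyclobutenone carrying the benzylated EGCG unit on its sp3 carbon; C4a and C8a come from a siloxyalkyne carrying the open ring F chain. O5 emerges as a free phenol, O7 as a benzyl ether and O1 as a silyl ether.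
3. The cyclobutenone is cut into a flavan-4-ylketene and benzyloxyacetylene ([2+2]); the ketene goes back through a 4β acetic acid side chain (Lewis-acid alkylation at C4) to perbenzylated EGCG, itself assembled from (−)-epigallocatechin and tri-O-benzylgallic acid.
4. The siloxyalkyne is cut at lower C4–C4a (acetylide on a primary triflate) and at lower C2–C3 (Evans glycolate aldol on 3,4,5-tris(benzyloxy)benzaldehyde, which sets both lower stereocentres).
5. Ring order: rings A, C and B come with epigallocatechin, the galloyl ring with the acid and ring E with the aldehyde; ring D is formed in step 18; ring F is closed last (O1–C2, Mitsunobu with inversion, step 21); hydrogenolysis ends the route.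

Key step: step 18

Remark: positions are numbered per flavan unit (upper = EGCG unit, lower = gallocatechin unit); rings D, F and E are the benzo, pyran and pendant aryl rings of the lower unit; the target SMILES is read as upper (2R,3R) with the interflavan bond 4β (trans to O3) and lower (2R,3S). "Octa-O-benzyl-EGCG-4β-yl" means perbenzylated EGCG bonded through C4 on the β face. The upper unit is drawn from (−)-epigallocatechin and commercial 3,4,5-tris(benzyloxy)benzoic acid, so that perbenzylated EGCG is reached through two defined intermediates.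

**Route**

Step 1
Reactants: 1 (−)-epigallocatechin
Product: 2 5,7,3',4',5'-penta-O-benzyl-(−)-epigallocatechin [(2R,3R)-5,7-bis(benzyloxy)-2-(3,4,5-tris(benzyloxy)phenyl)chroman-3-ol]
Conditions: BnBr (6 equiv), K2CO3, DMF, 0 °C to rt, under argon
Reagents that add atoms: benzyl bromide, BrCc1ccccc1
Why: Williamson etherification of the five phenols with a carbonate base that should not deprotonate the secondary C3 alcohol and should be too weak to open the pyran ring, so C2 and C3 should keep their configuration and O3 stays free.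

Step 2
Reactants: 2 5,7,3',4',5'-penta-O-benzyl-(−)-epigallocatechin; 3 3,4,5-tris(benzyloxy)benzoic acid (1.3 equiv)
Product: 4 octa-O-benzyl-EGCG [(2R,3R)-5,7-bis(benzyloxy)-2-(3,4,5-tris(benzyloxy)phenyl)chroman-3-yl 3,4,5-tris(benzyloxy)benzoate]
Conditions: DCC, DMAP, CH2Cl2, 0 °C to rt
Reagents that add atoms: none
Why: Steglich esterification, in which the acid is activated as its O-acylisourea and N-acylpyridinium and acylates the secondary C3 alcohol; the C3–O bond is not broken, so C3 keeps its configuration.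

Step 3
Reactants: 4 octa-O-benzyl-EGCG
Product: 5 4β-(2-ethoxyethoxy)-octa-O-benzyl-EGCG (2α-aryl; 3α-O-galloyl; 4β-alkoxy)
Conditions: DDQ (2 equiv), 2-ethoxyethanol (5 equiv), CH2Cl2, rt
Reagents that add atoms: 2-ethoxyethanol, CCOCCO
Why: DDQ benzylic oxidation, in which hydride abstraction at C4 (activated by the 5,7-dialkoxy ring A) gives a cation that the alcohol should trap anti to the 3-acyloxy group; the C4 configuration is not critical because the centre is ionised again in step 5.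

Step 4
Reactants: 6 allyl acetate
Product: 8 1-(allyloxy)-1-(tert-butyldimethylsilyloxy)ethene, via lithium enolate of allyl acetate 7 (not isolated)
Conditions: LiN(i-Pr)2 (commercial solution), THF, −78 °C; t-BuMe2SiCl, DMPU, −78 °C; cold pentane work-up, used at once below −20 °C
Reagents that add atoms: tert-butyldimethylsilyl chloride, CC(C)(C)[Si](C)(C)Cl
Why: Kinetic ester enolisation and O-silylation to the silyl ketene acetal, kept cold throughout so that the Ireland–Claisen rearrangement of the allyl ketene acetal cannot set in.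

Step 5
Reactants: 5 4β-(2-ethoxyethoxy)-octa-O-benzyl-EGCG; 8 1-(allyloxy)-1-(tert-butyldimethylsilyloxy)ethene (3 equiv)
Product: 9 allyl 2-(octa-O-benzyl-EGCG-4β-yl)acetate
Conditions: Me3SiOTf (0.3 equiv), CH2Cl2, −78 °C; Et3N quench
Reagents that add atoms: none
Why: Mukaiyama-type alkylation in which the Lewis acid ionises the C4 ether to the benzylic cation (or the 3,4-bridged acyloxonium ion of the α-gallate), and the ketene acetal should attack the β face anti to the 3-O-galloyl group, setting upper C4 as 4β (3,4-trans) as in known C4 substitutions of 2,3-cis flavans.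

Step 6
Reactants: 9 allyl 2-(octa-O-benzyl-EGCG-4β-yl)acetate
Product: 10 2-(octa-O-benzyl-EGCG-4β-yl)acetic acid
Conditions: Pd(PPh3)4 (5 mol %), morpholine, THF, rt; aq. citric acid work-up
Reagents that add atoms: none
Why: Tsuji–Trost deallylation, in which zerovalent palladium ionises the allyl ester and morpholine captures the allyl fragment under neutral conditions that should spare the gallate ester and the benzyl ethers.

Step 7
Reactants: 11 trichloroethylene
Product: 13 (E)-benzyl 1,2-dichlorovinyl ether, via dichloroacetylene 12 (not isolated)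
Conditions: BnOH, KH (2 equiv), THF, 0 °C; then 11, −50 °C to rt
Reagents that add atoms: benzyl alcohol, OCc1ccccc1
Why: Potassium benzyloxide dehydrochlorinates trichloroethylene and then adds anti to the dichloroacetylene formed, the established first stage of the dichlorovinyl ether route to ynol ethers.

Step 8
Reactants: 13 (E)-benzyl 1,2-dichlorovinyl ether
Product: 16 benzyloxyacetylene (benzyl ethynyl ether), via benzyl chloroethynyl ether 14 (not isolated), via lithium benzyloxyacetylide 15 (not isolated)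
Conditions: n-BuLi (2.2 equiv), THF, −78 to −40 °C; sat. aq. NH4Cl, −78 °C; cold work-up, kept as a cold solution
Reagents that add atoms: none
Why: β-Elimination of HCl, chlorine–lithium exchange and protonation should give the terminal ynol ether, which is kept cold because benzyl alkynyl ethers rearrange sigmatropically on warming.

Step 9
Reactants: 10 2-(octa-O-benzyl-EGCG-4β-yl)acetic acid; 16 benzyloxyacetylene (3 equiv)
Product: 19 3-(benzyloxy)-4-(octa-O-benzyl-EGCG-4β-yl)cyclobut-2-en-1-one (both epimers at the cyclobutenone sp3 carbon), via acid chloride 17 (not isolated), via flavanylketene 18 (not isolated)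
Conditions: (COCl)2, DMF (cat.), CH2Cl2, 0 °C to rt; evaporate; 16, Et3N (slow addition), CH2Cl2, 0 °C to rt
Reagents that add atoms: none
Why: Ketene–ynol ether [2+2] cycloaddition, in which the ketene carbonyl carbon bonds to the unsubstituted nucleophilic alkyne carbon and the ketene α-carbon to the alkoxy-bearing carbon, giving the 3-alkoxy-4-substituted cyclobutenone; the new ring stereocentre is left uncontrolled because it becomes sp2 in step 18.

Step 10
Reactants: 20 3,4,5-trihydroxybenzaldehyde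
Product: 21 3,4,5-tris(benzyloxy)benzaldehyde
Conditions: BnBr (3.5 equiv), K2CO3, DMF, 60 °C
Reagents that add atoms: benzyl bromide, BrCc1ccccc1
Why: Williamson etherification of the three phenols.

Step 11
Reactants: 22 (R)-4-benzyloxazolidin-2-one
Product: 24 (R)-4-benzyl-3-(benzyloxyacetyl)oxazolidin-2-one, via lithium salt of the oxazolidinone 23 (not isolated)
Conditions: n-BuLi, THF, −78 °C; BnOCH2COCl, −78 to 0 °C
Reagents that add atoms: benzyloxyacetyl chloride, O=C(Cl)COCc1ccccc1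
Why: N-Acylation of the lithiated Evans auxiliary with an acid chloride.

Step 12
Reactants: 24 (R)-4-benzyl-3-(benzyloxyacetyl)oxazolidin-2-one; 21 3,4,5-tris(benzyloxy)benzaldehyde
Product: 27 (R)-4-benzyl-3-[(2R,3S)-2-(benzyloxy)-3-hydroxy-3-(3,4,5-tris(benzyloxy)phenyl)propanoyl]oxazolidin-2-one, via dibutylboron Z-enolate 25 (not isolated), via boron aldolate 26 (not isolated)
Conditions: Bu2BOTf, Et3N, CH2Cl2, −78 to 0 °C; 21, −78 to 0 °C; pH 7 buffer, MeOH, H2O2, 0 °C
Reagents that add atoms: none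
Why: Evans syn glycolate aldol, in which the Z-boron enolate reacts through a closed Zimmerman–Traxler transition state and the benzyl group of the (R)-auxiliary shields one enolate face, setting both centres as (2R,3S), the threo pattern that becomes lower C3 (S) and lower C2 (S, inverted in step 21).

Step 13
Reactants: 27 aldol adduct
Product: 28 (R)-4-benzyl-3-[(2R,3S)-2-(benzyloxy)-3-(tert-butyldimethylsilyloxy)-3-(3,4,5-tris(benzyloxy)phenyl)propanoyl]oxazolidin-2-one
Conditions: t-BuMe2SiOTf, 2,6-lutidine, CH2Cl2, −78 to 0 °C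
Reagents that add atoms: tert-butyldimethylsilyl triflate, CC(C)(C)[Si](C)(C)OS(=O)(=O)C(F)(F)F
Why: Silylation of the hindered benzylic alcohol with a silyl triflate; because the neighbouring oxygen already carries its benzyl group from the aldol, the two lower oxygens are differentiated without any risk of silyl migration.

Step 14
Reactants: 28 silylated aldol adduct
Product: 29 (2S,3S)-2-(benzyloxy)-3-(tert-butyldimethylsilyloxy)-3-(3,4,5-tris(benzyloxy)phenyl)propan-1-ol
Conditions: LiBH4, MeOH (1 equiv), THF, 0 °C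
Reagents that add atoms: none
Why: Reductive cleavage of the N-acyl oxazolidinone by borohydride at the exocyclic carbonyl, releasing the auxiliary and leaving the silyl and benzyl ethers and both stereocentres untouched.

Step 15
Reactants: 29 primary alcohol
Product: 30 (2S,3S)-2-(benzyloxy)-3-(tert-butyldimethylsilyloxy)-3-(3,4,5-tris(benzyloxy)phenyl)propyl triflate
Conditions: Tf2O, 2,6-lutidine, CH2Cl2, −78 °C; cold work-up, used at once
Reagents that add atoms: triflic anhydride, O=S(=O)(OS(=O)(=O)C(F)(F)F)C(F)(F)F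
Why: O-Sulfonylation to a primary triflate, chosen because a β-alkoxy-branched primary carbon undergoes acetylide substitution reliably only with a very good leaving group.

Step 16
Reactants: 30 primary triflate
Product: 32 (4S,5S)-4-(benzyloxy)-5-(tert-butyldimethylsilyloxy)-5-(3,4,5-tris(benzyloxy)phenyl)pent-1-yne, via trimethylsilylalkyne 31 (not isolated)
Conditions: Me3SiC≡CH, n-BuLi, THF, −78 °C; 30, DMPU, −78 to −20 °C; then K2CO3, MeOH, rt
Reagents that add atoms: ethynyltrimethylsilane (as its lithium acetylide), C#C[Si](C)(C)C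
Why: SN2 alkylation of a lithium acetylide by the primary triflate (forming the future lower C4–C4a bond) followed by methanolytic C-desilylation, neither of which touches the stereocentres.

Step 17
Reactants: 32 terminal alkyne
Product: 35 (4S,5S)-4-(benzyloxy)-5-(tert-butyldimethylsilyloxy)-1-(triisopropylsilyloxy)-5-(3,4,5-tris(benzyloxy)phenyl)pent-1-yne, via lithium acetylide 33 (not isolated), via lithium ynolate 34 (not isolated)
Conditions: n-BuLi, THF, −78 °C; LiOOt-Bu (from t-BuOOH and LiN(SiMe3)2), −78 to 0 °C; i-Pr3SiOTf, −78 to 0 °C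
Reagents that add atoms: tert-butyl hydroperoxide (as its lithium salt), CC(C)(C)OO; triisopropylsilyl triflate, CC(C)[Si](C(C)C)(C(C)C)OS(=O)(=O)C(F)(F)F
Why: Oxidation of the lithium acetylide to the ynolate by the electrophilic oxygen of lithium tert-butyl peroxide, followed by O-silylation, which the bulky triisopropylsilyl group directs to oxygen to give the siloxyalkyne.

Step 18
Reactants: 19 3-(benzyloxy)-4-(octa-O-benzyl-EGCG-4β-yl)cyclobut-2-en-1-one; 35 siloxyalkyne (1.5 equiv)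
Product: 40 5-(benzyloxy)-2-[(2S,3S)-2-(benzyloxy)-3-(tert-butyldimethylsilyloxy)-3-(3,4,5-tris(benzyloxy)phenyl)propyl]-6-(octa-O-benzyl-EGCG-4β-yl)-3-(triisopropylsilyloxy)phenol, via vinylketene 36 (not isolated), via 4-vinylcyclobutenone 37 (not isolated), via dienylketene 38 (not isolated), via cyclohexadienone 39 (not isolated)
Conditions: toluene (0.1 M), 80 °C then 110 °C, sealed tube, under argon
Reagents that add atoms: none
Why: Heating should open the cyclobutenone by conrotatory 4π cleavage of its C(=O)–C(sp3) bond to the 3-benzyloxy vinylketene 36, whose ketene carbon is attacked by the nucleophilic, alkyl-bearing carbon of the siloxyalkyne in a regioselective [2+2] cycloaddition (new bonds lower C5–C4a and C8–C8a) to give 37. A second 4π opening (breaking C5–C8) gives dienylketene 38, and ring D is closed by disrotatory 6π electrocyclisation (C5–C6) to cyclohexadienone 39, which tautomerises to the phenol. This is the Danheiser benzannulation of cyclobutenones with siloxyalkynes, applied here to a cyclobutenone with a 3-alkoxy and a 4-alkyl substituent. No stereocentre is created: the cyclobutenone sp3 carbon becomes aromatic C6, so both epimers of 19 converge, and upper C4 is not involved. The step needs regioselectivity in the [2+2], which the polarisation of the ketene (electrophilic carbonyl carbon) and of the siloxyalkyne (nucleophilic carbon remote from oxygen) secures; it places the silyloxy carbon (C8a) para to C6 and delivers O5 free, O7 benzylated and O1 silylated. The bulky flavanyl group should rotate outward in the first opening, which keeps upper C4–H away from the ketene (no 1,5-hydrogen shift) and puts the substituent on the outside of the triene for the 6π closure.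

Step 19
Reactants: 40 ring D phenol
Product: 41 3,5-bis(benzyloxy)-4-(octa-O-benzyl-EGCG-4β-yl)-2-[(2S,3S)-2-(benzyloxy)-3-(tert-butyldimethylsilyloxy)-3-(3,4,5-tris(benzyloxy)phenyl)propyl]phenyl triisopropylsilyl ether
Conditions: BnBr, K2CO3, Bu4NI (cat.), DMF, rt
Reagents that add atoms: benzyl bromide, BrCc1ccccc1
Why: Williamson etherification of the only free phenol (lower O5), which must be capped at this point because O5 and O1 are both ortho to the C4a side chain and either could otherwise close ring F.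

Step 20
Reactants: 41 fully protected open-chain dimer
Product: 42 3,5-bis(benzyloxy)-4-(octa-O-benzyl-EGCG-4β-yl)-2-[(2S,3S)-2-(benzyloxy)-3-hydroxy-3-(3,4,5-tris(benzyloxy)phenyl)propyl]phenol
Conditions: Bu4NF, AcOH, THF, 0 °C to rt
Reagents that add atoms: none
Why: Fluoride cleavage of the aryl triisopropylsilyl ether and the benzylic tert-butyldimethylsilyl ether, buffered with acetic acid so that the gallate ester should not be attacked.

Step 21
Reactants: 42 phenol–benzylic alcohol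
Product: 43 tetradeca-O-benzyl EGCG-(4β→6)-gallocatechin (lower unit 2R,3S; 3-O-benzyl)
Conditions: PPh3, DIAD, THF (0.01 M), 0 °C to rt
Reagents that add atoms: none
Why: Intramolecular Mitsunobu etherification in which the C8a phenol displaces the activated benzylic oxygen at lower C2 with inversion (S to R), closing the six-membered ring F as the 2,3-trans isomer while the C3 benzyl ether is untouched.

Step 22
Reactants: 43 tetradeca-O-benzyl dimer
Product: 44 CNP0271447.2, EGCG-(4β→6)-gallocatechin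
Conditions: H2 (1 atm), Pd(OH)2/C, THF/MeOH/H2O, rt
Reagents that add atoms: none
Why: Hydrogenolysis of the fourteen benzyl ethers, under which the gallate ester, the two pyran C–O bonds and the interflavan bond are expected to survive as in other proanthocyanidin end-games.

**Compound list**

1 | (−)-epigallocatechin | O[C@@H]1Cc2c(O)cc(O)cc2O[C@@H]1c1cc(O)c(O)c(O)c1 | starting material
2 | 5,7,3',4',5'-penta-O-benzyl-(−)-epigallocatechin | O[C@@H]1Cc2c(OCc9ccccc9)cc(OCc9ccccc9)cc2O[C@@H]1c8cc(OCc9ccccc9)c(OCc9ccccc9)c(OCc9ccccc9)c8 | intermediate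
3 | 3,4,5-tris(benzyloxy)benzoic acid | O=C(O)c8cc(OCc9ccccc9)c(OCc9ccccc9)c(OCc9ccccc9)c8 | starting material
4 | octa-O-benzyl-EGCG | O=C(O[C@@H]1Cc2c(OCc9ccccc9)cc(OCc9ccccc9)cc2O[C@@H]1c8cc(OCc9ccccc9)c(OCc9ccccc9)c(OCc9ccccc9)c8)c8cc(OCc9ccccc9)c(OCc9ccccc9)c(OCc9ccccc9)c8 | intermediate
5 | 4β-(2-ethoxyethoxy)-octa-O-benzyl-EGCG | O=C(O[C@@H]1[C@@H](OCCOCC)c2c(OCc9ccccc9)cc(OCc9ccccc9)cc2O[C@@H]1c8cc(OCc9ccccc9)c(OCc9ccccc9)c(OCc9ccccc9)c8)c8cc(OCc9ccccc9)c(OCc9ccccc9)c(OCc9ccccc9)c8 | intermediate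
6 | allyl acetate | CC(=O)OCC=C | starting material
7 | lithium enolate of allyl acetate | [Li+].[O-]C(=C)OCC=C | intermediate
8 | 1-(allyloxy)-1-(tert-butyldimethylsilyloxy)ethene | C=C(OCC=C)O[Si](C)(C)C(C)(C)C | intermediate
9 | allyl 2-(octa-O-benzyl-EGCG-4β-yl)acetate | O=C(O[C@@H]1[C@@H](CC(=O)OCC=C)c2c(OCc9ccccc9)cc(OCc9ccccc9)cc2O[C@@H]1c8cc(OCc9ccccc9)c(OCc9ccccc9)c(OCc9ccccc9)c8)c8cc(OCc9ccccc9)c(OCc9ccccc9)c(OCc9ccccc9)c8 | intermediate
10 | 2-(octa-O-benzyl-EGCG-4β-yl)acetic acid | O=C(O[C@@H]1[C@@H](CC(=O)O)c2c(OCc9ccccc9)cc(OCc9ccccc9)cc2O[C@@H]1c8cc(OCc9ccccc9)c(OCc9ccccc9)c(OCc9ccccc9)c8)c8cc(OCc9ccccc9)c(OCc9ccccc9)c(OCc9ccccc9)c8 | intermediate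
11 | trichloroethylene | ClC=C(Cl)Cl | starting material
12 | dichloroacetylene | ClC#CCl | intermediate
13 | (E)-benzyl 1,2-dichlorovinyl ether | Cl/C=C(/Cl)OCc1ccccc1 | intermediate
14 | benzyl chloroethynyl ether | ClC#COCc1ccccc1 | intermediate
15 | lithium benzyloxyacetylide | [Li+].[C-]#COCc1ccccc1 | intermediate
16 | benzyloxyacetylene | C#COCc1ccccc1 | intermediate
17 | 2-(octa-O-benzyl-EGCG-4β-yl)acetyl chloride | O=C(O[C@@H]1[C@@H](CC(=O)Cl)c2c(OCc9ccccc9)cc(OCc9ccccc9)cc2O[C@@H]1c8cc(OCc9ccccc9)c(OCc9ccccc9)c(OCc9ccccc9)c8)c8cc(OCc9ccccc9)c(OCc9ccccc9)c(OCc9ccccc9)c8 | intermediate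
18 | (octa-O-benzyl-EGCG-4β-yl)ketene | O=C(O[C@@H]1[C@@H](C=C=O)c2c(OCc9ccccc9)cc(OCc9ccccc9)cc2O[C@@H]1c8cc(OCc9ccccc9)c(OCc9ccccc9)c(OCc9ccccc9)c8)c8cc(OCc9ccccc9)c(OCc9ccccc9)c(OCc9ccccc9)c8 | intermediate
19 | 3-(benzyloxy)-4-(octa-O-benzyl-EGCG-4β-yl)cyclobut-2-en-1-one (both epimers at the ring sp3 carbon) | O=C(O[C@@H]1[C@@H](C3C(=O)C=C3OCc9ccccc9)c2c(OCc9ccccc9)cc(OCc9ccccc9)cc2O[C@@H]1c8cc(OCc9ccccc9)c(OCc9ccccc9)c(OCc9ccccc9)c8)c8cc(OCc9ccccc9)c(OCc9ccccc9)c(OCc9ccccc9)c8 | intermediate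
20 | 3,4,5-trihydroxybenzaldehyde | O=Cc1cc(O)c(O)c(O)c1 | starting material
21 | 3,4,5-tris(benzyloxy)benzaldehyde | O=Cc8cc(OCc9ccccc9)c(OCc9ccccc9)c(OCc9ccccc9)c8 | intermediate
22 | (R)-4-benzyloxazolidin-2-one | O=C1N[C@H](Cc2ccccc2)CO1 | starting material
23 | lithium salt of (R)-4-benzyloxazolidin-2-one | [Li+].O=C1[N-][C@H](Cc2ccccc2)CO1 | intermediate
24 | (R)-4-benzyl-3-(benzyloxyacetyl)oxazolidin-2-one | O=C(COCc1ccccc1)N1[C@H](Cc2ccccc2)COC1=O | intermediate
25 | dibutylboron Z-enolate of 24 | O=C1OC[C@@H](Cc2ccccc2)N1/C(OB(CCCC)CCCC)=C/OCc1ccccc1 | intermediate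
26 | dibutylboron aldolate of 27 | O=C(N1[C@H](Cc2ccccc2)COC1=O)[C@H](OCc9ccccc9)[C@H](c8cc(OCc9ccccc9)c(OCc9ccccc9)c(OCc9ccccc9)c8)OB(CCCC)CCCC | intermediate
27 | (R)-4-benzyl-3-[(2R,3S)-2-(benzyloxy)-3-hydroxy-3-(3,4,5-tris(benzyloxy)phenyl)propanoyl]oxazolidin-2-one | O=C(N1[C@H](Cc2ccccc2)COC1=O)[C@H](OCc9ccccc9)[C@H](c8cc(OCc9ccccc9)c(OCc9ccccc9)c(OCc9ccccc9)c8)O | intermediate
28 | 3-O-tert-butyldimethylsilyl ether of 27 | O=C(N1[C@H](Cc2ccccc2)COC1=O)[C@H](OCc9ccccc9)[C@H](c8cc(OCc9ccccc9)c(OCc9ccccc9)c(OCc9ccccc9)c8)O[Si](C)(C)C(C)(C)C | intermediate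
29 | (2S,3S)-2-(benzyloxy)-3-(tert-butyldimethylsilyloxy)-3-(3,4,5-tris(benzyloxy)phenyl)propan-1-ol | OC[C@H](OCc9ccccc9)[C@H](c8cc(OCc9ccccc9)c(OCc9ccccc9)c(OCc9ccccc9)c8)O[Si](C)(C)C(C)(C)C | intermediate
30 | triflate of 29 | FC(F)(F)S(=O)(=O)OC[C@H](OCc9ccccc9)[C@H](c8cc(OCc9ccccc9)c(OCc9ccccc9)c(OCc9ccccc9)c8)O[Si](C)(C)C(C)(C)C | intermediate
31 | (4S,5S)-4-(benzyloxy)-5-(tert-butyldimethylsilyloxy)-1-(trimethylsilyl)-5-(3,4,5-tris(benzyloxy)phenyl)pent-1-yne | C[Si](C)(C)C#CC[C@H](OCc9ccccc9)[C@H](c8cc(OCc9ccccc9)c(OCc9ccccc9)c(OCc9ccccc9)c8)O[Si](C)(C)C(C)(C)C | intermediate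
32 | (4S,5S)-4-(benzyloxy)-5-(tert-butyldimethylsilyloxy)-5-(3,4,5-tris(benzyloxy)phenyl)pent-1-yne | C#CC[C@H](OCc9ccccc9)[C@H](c8cc(OCc9ccccc9)c(OCc9ccccc9)c(OCc9ccccc9)c8)O[Si](C)(C)C(C)(C)C | intermediate
33 | lithium acetylide of 32 | [Li+].[C-]#CC[C@H](OCc9ccccc9)[C@H](c8cc(OCc9ccccc9)c(OCc9ccccc9)c(OCc9ccccc9)c8)O[Si](C)(C)C(C)(C)C | intermediate
34 | lithium ynolate from 33 | [Li+].[O-]C#CC[C@H](OCc9ccccc9)[C@H](c8cc(OCc9ccccc9)c(OCc9ccccc9)c(OCc9ccccc9)c8)O[Si](C)(C)C(C)(C)C | intermediate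
35 | (4S,5S)-4-(benzyloxy)-5-(tert-butyldimethylsilyloxy)-1-(triisopropylsilyloxy)-5-(3,4,5-tris(benzyloxy)phenyl)pent-1-yne | CC(C)[Si](C(C)C)(C(C)C)OC#CC[C@H](OCc9ccccc9)[C@H](c8cc(OCc9ccccc9)c(OCc9ccccc9)c(OCc9ccccc9)c8)O[Si](C)(C)C(C)(C)C | intermediate
36 | 3-(benzyloxy)-4-(octa-O-benzyl-EGCG-4β-yl)buta-1,3-dien-1-one (vinylketene; flavanyl trans to the ketene arm) | O=C(O[C@@H]1[C@@H](/C=C(OCc9ccccc9)/C=C=O)c2c(OCc9ccccc9)cc(OCc9ccccc9)cc2O[C@@H]1c8cc(OCc9ccccc9)c(OCc9ccccc9)c(OCc9ccccc9)c8)c8cc(OCc9ccccc9)c(OCc9ccccc9)c(OCc9ccccc9)c8 | intermediate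
37 | 4-vinylcyclobutenone [2+2] adduct of 36 and 35 (2-alkyl; 3-triisopropylsilyloxy; 4-[1-benzyloxy-2-flavanylvinyl]; ring sp3 centre undefined) | O=C(O[C@@H]1[C@@H](/C=C(OCc9ccccc9)/C3C(=O)C(C[C@H](OCc9ccccc9)[C@H](c8cc(OCc9ccccc9)c(OCc9ccccc9)c(OCc9ccccc9)c8)O[Si](C)(C)C(C)(C)C)=C3O[Si](C(C)C)(C(C)C)C(C)C)c2c(OCc9ccccc9)cc(OCc9ccccc9)cc2O[C@@H]1c8cc(OCc9ccccc9)c(OCc9ccccc9)c(OCc9ccccc9)c8)c8cc(OCc9ccccc9)c(OCc9ccccc9)c(OCc9ccccc9)c8 | intermediate
38 | dienylketene from 37 (central alkene with the ketene arm cis to the benzyloxyvinyl arm) | O=C(O[C@@H]1[C@@H](/C=C(OCc9ccccc9)/C=C(/O[Si](C(C)C)(C(C)C)C(C)C)C(C[C@H](OCc9ccccc9)[C@H](c8cc(OCc9ccccc9)c(OCc9ccccc9)c(OCc9ccccc9)c8)O[Si](C)(C)C(C)(C)C)=C=O)c2c(OCc9ccccc9)cc(OCc9ccccc9)cc2O[C@@H]1c8cc(OCc9ccccc9)c(OCc9ccccc9)c(OCc9ccccc9)c8)c8cc(OCc9ccccc9)c(OCc9ccccc9)c(OCc9ccccc9)c8 | intermediate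
39 | cyclohexa-2,4-dienone from 38 (sp3 carbon bearing H and the flavanyl group; centre undefined) | O=C(O[C@@H]1[C@@H](C3C(=O)C(C[C@H](OCc9ccccc9)[C@H](c8cc(OCc9ccccc9)c(OCc9ccccc9)c(OCc9ccccc9)c8)O[Si](C)(C)C(C)(C)C)=C(O[Si](C(C)C)(C(C)C)C(C)C)C=C3OCc9ccccc9)c2c(OCc9ccccc9)cc(OCc9ccccc9)cc2O[C@@H]1c8cc(OCc9ccccc9)c(OCc9ccccc9)c(OCc9ccccc9)c8)c8cc(OCc9ccccc9)c(OCc9ccccc9)c(OCc9ccccc9)c8 | intermediate
40 | ring D phenol: 5-(benzyloxy)-2-[(2S,3S)-2-(benzyloxy)-3-(tert-butyldimethylsilyloxy)-3-(3,4,5-tris(benzyloxy)phenyl)propyl]-6-(octa-O-benzyl-EGCG-4β-yl)-3-(triisopropylsilyloxy)phenol | O=C(O[C@@H]1[C@@H](c3c(O)c(C[C@H](OCc9ccccc9)[C@H](c8cc(OCc9ccccc9)c(OCc9ccccc9)c(OCc9ccccc9)c8)O[Si](C)(C)C(C)(C)C)c(O[Si](C(C)C)(C(C)C)C(C)C)cc3OCc9ccccc9)c2c(OCc9ccccc9)cc(OCc9ccccc9)cc2O[C@@H]1c8cc(OCc9ccccc9)c(OCc9ccccc9)c(OCc9ccccc9)c8)c8cc(OCc9ccccc9)c(OCc9ccccc9)c(OCc9ccccc9)c8 | intermediate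
41 | O5-benzyl ether of 40 | O=C(O[C@@H]1[C@@H](c3c(OCc9ccccc9)c(C[C@H](OCc9ccccc9)[C@H](c8cc(OCc9ccccc9)c(OCc9ccccc9)c(OCc9ccccc9)c8)O[Si](C)(C)C(C)(C)C)c(O[Si](C(C)C)(C(C)C)C(C)C)cc3OCc9ccccc9)c2c(OCc9ccccc9)cc(OCc9ccccc9)cc2O[C@@H]1c8cc(OCc9ccccc9)c(OCc9ccccc9)c(OCc9ccccc9)c8)c8cc(OCc9ccccc9)c(OCc9ccccc9)c(OCc9ccccc9)c8 | intermediate
42 | 3,5-bis(benzyloxy)-4-(octa-O-benzyl-EGCG-4β-yl)-2-[(2S,3S)-2-(benzyloxy)-3-hydroxy-3-(3,4,5-tris(benzyloxy)phenyl)propyl]phenol | O=C(O[C@@H]1[C@@H](c3c(OCc9ccccc9)c(C[C@H](OCc9ccccc9)[C@H](c8cc(OCc9ccccc9)c(OCc9ccccc9)c(OCc9ccccc9)c8)O)c(O)cc3OCc9ccccc9)c2c(OCc9ccccc9)cc(OCc9ccccc9)cc2O[C@@H]1c8cc(OCc9ccccc9)c(OCc9ccccc9)c(OCc9ccccc9)c8)c8cc(OCc9ccccc9)c(OCc9ccccc9)c(OCc9ccccc9)c8 | intermediate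
43 | tetradeca-O-benzyl EGCG-(4β→6)-gallocatechin (lower 2R,3S) | O=C(O[C@@H]1[C@@H](c3c(OCc9ccccc9)c4C[C@H](OCc9ccccc9)[C@@H](c8cc(OCc9ccccc9)c(OCc9ccccc9)c(OCc9ccccc9)c8)Oc4cc3OCc9ccccc9)c2c(OCc9ccccc9)cc(OCc9ccccc9)cc2O[C@@H]1c8cc(OCc9ccccc9)c(OCc9ccccc9)c(OCc9ccccc9)c8)c8cc(OCc9ccccc9)c(OCc9ccccc9)c(OCc9ccccc9)c8 | intermediate
44 | CNP0271447.2, EGCG-(4β→6)-gallocatechin | O=C(O[C@@H]1[C@@H](c2c(O)cc3c(c2O)C[C@H](O)[C@@H](c2cc(O)c(O)c(O)c2)O3)c2c(O)cc(O)cc2O[C@@H]1c1cc(O)c(O)c(O)c1)c1cc(O)c(O)c(O)c1 | target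

**Step count and risks**

Total step count: 22. Longest linear sequence: 12 steps (steps 10, 12, 13, 14, 15, 16, 17, 18, 19, 20, 21, 22; from 20 to 44).

Steps most likely to fail:

1. Step 18 (benzannulation). The vinylogous-ester cyclobutenone may open only at temperatures at which the vinylketene is diverted: inward rotation followed by a 1,5-hydrogen shift from upper C4–H, acylation of the product phenol by ketene, or thermal decay of the siloxyalkyne. The fallback gives up the construction of ring D and joins the upper C4 cation to a preformed lower unit by Friedel–Crafts-type arylation with C8 blocked; it sets out from compound 5 and comes back at compound 44. Commercial (+)-gallocatechin would be benzylated (BnBr, K2CO3, DMF) to 5,7,3',4',5'-penta-O-benzyl-(+)-gallocatechin F1 and brominated at C8 (N-bromosuccinimide, CH2Cl2, −78 °C to rt) to 8-bromo-5,7,3',4',5'-penta-O-benzyl-(+)-gallocatechin F2. Compound 5 and an excess of F2 would be treated with Me3SiOTf in CH2Cl2 at −78 °C, so that the C4 cation is attacked by the only free position of ring D (C6) on the β face, to give the 8-bromo trideca-O-benzyl dimer F3. Hydrogenolysis of F3 over Pd(OH)2/C with Et3N should remove the thirteen benzyl groups and the bromine and give 44.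

2. Step 9 (ketene [2+2]). Dimerisation of the hindered monoalkylketene and sigmatropic decay or polymerisation of benzyloxyacetylene may outrun the cross cycloaddition. The fallback carries the alkoxy group in on a robust alkyne and exchanges it afterwards; it sets out from compound 10 and comes back at compound 19. The acid chloride from 10 would be dehydrochlorinated with Et3N in a large excess of commercial ethoxyacetylene to give 3-ethoxy-4-(octa-O-benzyl-EGCG-4β-yl)cyclobut-2-en-1-one F4. Acid-catalysed alkoxy exchange of this vinylogous ester with benzyl alcohol (pyridinium p-toluenesulfonate, toluene, 50 °C, reduced pressure to remove ethanol) should then give 19. The double bond should stay in place because its migration would need an antiaromatic hydroxycyclobutadiene.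

3. Step 5 (C4 alkylation). The allyl ketene acetal may undergo Ireland–Claisen rearrangement before it is captured, and the C4 cation may instead be intercepted by ring A of a second molecule (oligomerisation). The fallback uses a stable allyl nucleophile and oxidative cleavage; it sets out from compound 5 and comes back at compound 10. Compound 5 and allyltrimethylsilane with Me3SiOTf in CH2Cl2 at −78 °C should give 4β-allyl-octa-O-benzyl-EGCG F5. Dihydroxylation and cleavage (OsO4 cat., N-methylmorpholine N-oxide; then NaIO4) should give (octa-O-benzyl-EGCG-4β-yl)acetaldehyde F6, and Pinnick oxidation (NaClO2, NaH2PO4, 2-methyl-2-butene, t-BuOH/H2O) should give 10.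

**Further compounds**

F1 | step 18 | 5,7,3',4',5'-penta-O-benzyl-(+)-gallocatechin | O[C@H]1Cc2c(OCc9ccccc9)cc(OCc9ccccc9)cc2O[C@@H]1c8cc(OCc9ccccc9)c(OCc9ccccc9)c(OCc9ccccc9)c8
F2 | step 18 | 8-bromo-5,7,3',4',5'-penta-O-benzyl-(+)-gallocatechin | O[C@H]1Cc2c(OCc9ccccc9)cc(OCc9ccccc9)c(Br)c2O[C@@H]1c8cc(OCc9ccccc9)c(OCc9ccccc9)c(OCc9ccccc9)c8
F3 | step 18 | 8-bromo trideca-O-benzyl EGCG-(4β→6)-gallocatechin (lower 3-OH free) | O=C(O[C@@H]1[C@@H](c3c(OCc9ccccc9)c(Br)c4c(c3OCc9ccccc9)C[C@H](O)[C@@H](c8cc(OCc9ccccc9)c(OCc9ccccc9)c(OCc9ccccc9)c8)O4)c2c(OCc9ccccc9)cc(OCc9ccccc9)cc2O[C@@H]1c8cc(OCc9ccccc9)c(OCc9ccccc9)c(OCc9ccccc9)c8)c8cc(OCc9ccccc9)c(OCc9ccccc9)c(OCc9ccccc9)c8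
F4 | step 9 | 3-ethoxy-4-(octa-O-benzyl-EGCG-4β-yl)cyclobut-2-en-1-one | O=C(O[C@@H]1[C@@H](C3C(=O)C=C3OCC)c2c(OCc9ccccc9)cc(OCc9ccccc9)cc2O[C@@H]1c8cc(OCc9ccccc9)c(OCc9ccccc9)c(OCc9ccccc9)c8)c8cc(OCc9ccccc9)c(OCc9ccccc9)c(OCc9ccccc9)c8
F5 | step 5 | 4β-allyl-octa-O-benzyl-EGCG | O=C(O[C@@H]1[C@@H](CC=C)c2c(OCc9ccccc9)cc(OCc9ccccc9)cc2O[C@@H]1c8cc(OCc9ccccc9)c(OCc9ccccc9)c(OCc9ccccc9)c8)c8cc(OCc9ccccc9)c(OCc9ccccc9)c(OCc9ccccc9)c8
F6 | step 5 | (octa-O-benzyl-EGCG-4β-yl)acetaldehyde | O=C(O[C@@H]1[C@@H](CC=O)c2c(OCc9ccccc9)cc(OCc9ccccc9)cc2O[C@@H]1c8cc(OCc9ccccc9)c(OCc9ccccc9)c(OCc9ccccc9)c8)c8cc(OCc9ccccc9)c(OCc9ccccc9)c(OCc9ccccc9)c8
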